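## Structural features

The target is an isoflavone: a benzene ring A fused through C4a–C8a to a pyran-4-one ring C, with a 3,4-dimethoxyphenyl ring B joined to C3 by a single C3–C1' bond. Ring A carries four contiguous substituents besides the fusion atoms: O1 on C8a, a 3-methylbut-2-enyl (prenyl) chain on C8, a free hydroxyl on C7 and a methoxy group on C6, so only C5 bears hydrogen. There is no stereocentre, and the side-chain alkene ends in two identical methyl groups, so no configuration has to be set. The fragile points are the prenyl group next to a free phenol (acid closes it to a dimethylchroman, and it is open to hydrogenation and oxidation), the pyranone C2 (hydroxide or alkoxide can add there and open ring C), and the aryl methyl ethers under strong Lewis acids. The real difficulty is regiochemical: O6 must become the methyl ether and O7 the free phenol, and the prenyl carbon must go to C8 and not to C6 or to oxygen. The feature used here is that O1 and the C4 carbonyl sit on the neighbouring ring A carbons C8a and C4a, the two carbons of an aryne triple bond, so ring C can be closed by adding an oxygen nucleophile and an acyl electrophile across an aryne. With a symmetrical 4,5-methylenedioxy aryne the two ring A oxygens arrive without any regiochemical question, and they are told apart afterwards because 7-OH is conjugated with the C4 carbonyl and 6-OH is not.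

## Logic of the disconnections

17 to 16: the C8–CH2 bond of the prenyl group is cut and traced back to an O7–C(CH3)2 ether bond through a [3,3] shift. The cut is made there because the shift delivers carbon only to a position ortho to O7, and C6 is blocked. The gain is that the C–C bond on a crowded ring comes from an easily made C–O bond. The forward step must be run without acid so that the new ortho-prenyl phenol does not cyclise.

16 to 15: the vinyl group is taken back to an ethynyl group. Tertiary propargyl aryl ethers form much more readily than tertiary allyl aryl ethers. The forward step needs a hydrogenation that stops at the alkene and spares the C2=C3 bond of ring C.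

15 to 14: the O6–CH3 bond is cut. It is placed after the O7 ether so that the methyl group goes to the only phenol left. The demand is trivial.

14 to 11 and 12: the O7–C(CH3)2 bond is cut. This removes the whole side chain and leaves a catechol and a commodity alcohol. The forward step must alkylate 7-OH and not 6-OH, which rests on the higher acidity of the hydroxyl para to the C4 carbonyl and on the use of one equivalent of base.

11 to 10: the two O–H bonds are traced back to one O–CH2–O bridge. The bridge makes ring A symmetrical for the ring-forming step and can be opened by a reagent that leaves aryl methyl ethers alone. The forward step must cleave the acetal without touching the three other ether groups.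

10 to 5 and 8: the O1–C8a and C4–C4a bonds are cut, which opens ring C. This separates the molecule into an aryne precursor for ring A and a three-carbon formyl ester that already holds ring B, C2, C3 and C4. Both partners are two or three steps from bulk chemicals and the aryne is symmetrical. The forward step must arylate the enolate on oxygen and must close the ring before the aryl anion is protonated.

8 to 6 and 7: the C2–C3 bond between the formyl carbon and the benzylic carbon is cut. This is a crossed ester condensation with a formate that cannot enolise. The only demand is to drive the equilibrium with a full equivalent of base.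

5 to 2: the C–Si and O–S bonds are cut. Silicon is delivered from oxygen to the ortho carbon after halogen–lithium exchange, so the ortho relation of the two groups is fixed by the position of bromine. The forward step needs low temperature so that the aryllithium rearranges and does not decompose.

2 to 1: the C–Br bond is cut. Bromination must go to C6 of the benzodioxole, which is ortho to the hydroxyl, para to a ring oxygen and unhindered.

## Other disconnections considered

Alternative 1: The cut goes through C5–C6 and C7–C8, so ring A would be assembled from a 2-pyrone holding C5, C4a, C8a and C8 and a two-carbon ketene acetal holding C6 and C7.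
- Forward step: methyl 4-acetoxy-3-(3-methylbut-2-enyl)-2-oxo-2H-pyran-5-carboxylate A2 would take up 2-methoxy-1,1-bis(trimethylsilyloxy)ethene A3 across C3 and C6 in a Diels–Alder reaction of inverse electron demand. Loss of CO2 from the bridged lactone and of Me3SiOH would then give methyl 2-acetoxy-4-hydroxy-5-methoxy-3-(3-methylbut-2-enyl)benzoate A1.
- In its favour: the 6-methoxy and 7-hydroxy groups would be distinct from the moment ring A forms, and the prenyl group would already sit on C8. On this point the alternative is better than the chosen plan, which separates the two oxygens by acidity and needs a sigmatropic shift for the prenyl group. The reaction class is also well established, whereas the chosen key step is not.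
- Against it: A2 is not a simple compound (C-prenylation of a 4-hydroxypyrone competes with O-prenylation). A1 is only ring A, so the ester carbon would still have to become C4 by acylation of an arylacetic carbanion, formylation and ring closure, all while a prenyl group and a free phenol are carried along.
- Comparison: neither plan has stereochemistry to set. The alternative is the better one on oxygen differentiation, but it is linear and longer, whereas the chosen plan joins all three rings in one step.

Alternative 2: The cut is the C4a–C8a bond, with ring A traced back to a four-membered ring derived from a squarate ester.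
- Forward step: heating 4-ethenyl-4-methoxy-2-(3-methylbut-2-enyl)-3-(propan-2-yloxy)cyclobut-2-en-1-one A5 would open it to a dienylketene. A 6-pi electrocyclisation followed by tautomerisation would give 4-methoxy-2-(3-methylbut-2-enyl)-3-(propan-2-yloxy)phenol A4.
- In its favour: every substituent of ring A would be placed by the order of additions to the squarate, and the two oxygens would be distinct as methyl and isopropyl ethers from the start. This regiocontrol by construction is better than that of the chosen plan. The rearrangement itself is a known reaction type.
- Against it: A4 lacks C4, C3, C2 and ring B. The arylacetyl group would have to be put on C4a by a Friedel–Crafts or Fries reaction in the presence of an acid-sensitive prenyl group. The isopropyl ether would have to be removed at the end with a Lewis acid next to that prenyl group, where chroman formation threatens. Addition of a prenyl organometallic to the squarate can also occur at either allyl terminus.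
- Comparison: the alternative is more secure on ring A regiochemistry. The chosen plan is shorter and more convergent, and it brings in the prenyl group last, so no acidic step follows it.

Alternative 3: The cut is the O1–C8a bond only, with ring C closed on a complete ring A.
- Forward step: the enol oxygen of 1-[2-bromo-5-methoxy-4-(methoxymethoxy)-3-(3-methylbut-2-enyl)phenyl]-2-(3,4-dimethoxyphenyl)-3-hydroxyprop-2-en-1-one A7 would displace bromide under CuI (monovalent copper) and K2CO3 in an Ullmann-type ether formation. This would give 3-(3,4-dimethoxyphenyl)-6-methoxy-7-(methoxymethoxy)-8-(3-methylbut-2-enyl)chromen-4-one A6, from which the methoxymethyl group would then be removed.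
- In its favour: the reaction type is established for chromones. Because it is intramolecular, arylation on oxygen is the only sensible outcome, so this closure is more secure than the chosen key step, where oxygen must compete with carbon.
- Against it: A7 is a pentasubstituted benzene whose bromine lies between the acyl and prenyl groups, which should slow the copper step. Its preparation needs regiocontrolled bromination, prenylation, acylation and formylation in a long linear sequence. The final acidic deprotection sits next to the prenyl group. Only one ring bond is formed, against two in the chosen step.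
- Comparison: both plans close ring C last or nearly last. The alternative is better on precedent, and the chosen plan is better on step count and on the simplicity of the ring A partner.

Key step: step 4

Remark on the chemistry: compound 8 is written as the hydrogen-bonded Z-enol; it equilibrates with its aldehyde tautomer and both give the same enolate, so the tautomer composition is of no consequence. Compound 5 can also be bought, in which case steps 1 and 2 fall away.

## Route

Step 1
Reactants: 1 sesamol (1,3-benzodioxol-5-ol)
Product: 2 6-bromo-1,3-benzodioxol-5-ol
Conditions: NBS (1.0 equiv), CH2Cl2, −78 → 0 °C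
Reagents that add atoms: N-bromosuccinimide, O=C1CCC(=O)N1Br
Why: Electrophilic aromatic bromination; C6 is ortho to the hydroxyl, para to a dioxole oxygen and unhindered, whereas C4 is flanked on both sides, so monobromination at C6 is expected at low temperature.

Step 2
Reactants: 2 6-bromo-1,3-benzodioxol-5-ol
Product: 5 6-(trimethylsilyl)-1,3-benzodioxol-5-yl trifluoromethanesulfonate, via bromoaryl trimethylsilyl ether 3 (not isolated), via lithium 2-silylphenoxide 4 (not isolated)
Conditions: HMDS, THF, 70 °C, then evaporation; n-BuLi, THF, −100 → −80 °C; Tf2O, −100 → −80 °C; aq. NaHCO3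
Reagents that add atoms: hexamethyldisilazane, C[Si](C)(C)N[Si](C)(C)C; trifluoromethanesulfonic anhydride, O=S(=O)(OS(=O)(=O)C(F)(F)F)C(F)(F)F
Why: O-silylation, then bromine–lithium exchange sets off a 1,3-retro-Brook shift of silicon from oxygen to the ortho carbon, and the lithium phenoxide is trapped as the triflate; this one-pot sequence is the standard way to ortho-silylaryl triflates.

Step 3
Reactants: 6 methyl (3,4-dimethoxyphenyl)acetate; 7 methyl formate
Product: 8 methyl (Z)-2-(3,4-dimethoxyphenyl)-3-hydroxyacrylate
Conditions: NaH (2.5 equiv), HCO2Me (4 equiv), THF, 0 °C → rt; then 1 M HCl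
Reagents that add atoms: none
Why: Crossed Claisen condensation (C-formylation) of the ester enolate with a formate that cannot enolise; the product is drawn out of the equilibrium as its sodium enolate and is released on acidification as the chelated Z-enol.

Step 4
Reactants: 5 6-(trimethylsilyl)-1,3-benzodioxol-5-yl trifluoromethanesulfonate; 8 methyl (Z)-2-(3,4-dimethoxyphenyl)-3-hydroxyacrylate
Product: 10 7-(3,4-dimethoxyphenyl)-[1,3]dioxolo[4,5-g]chromen-8-one (6,7-methylenedioxy-3',4'-dimethoxyisoflavone), via 4,5-methylenedioxybenzyne 9 (not isolated)
Conditions: CsF (4 equiv), THF, 65 °C, 5 (1.3 equiv) added over 4 h by syringe pump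
Reagents that add atoms: none
Why: Proposed new method: fluoride attacks silicon of 5 and triflate leaves to give aryne 9, whose two reactive carbons are equivalent by symmetry, so no regiochemical question arises on the aryne side. The caesium enolate of 8 is expected to add through oxygen, because its carbon terminus is fully substituted and flanked by the aryl and ester groups, which gives an aryl enol ether with an anion on the ortho carbon. On the Z-configured enol ether this anion lies cis to the ester and closes ring C by a 6-exo-trig addition to the ester carbonyl; collapse of the tetrahedral intermediate with loss of methoxide gives the pyranone, so O1–C8a and C4–C4a are formed in one operation. The closest known reaction type is the CsF-promoted coupling of arynes with methyl salicylates to xanthones, in which a phenoxide plays the part taken here by the enolate. No stereocentre is formed. The step needs arylation on oxygen and not on carbon, and ring closure and not protonation of the aryl anion; the cost of making a quaternary carbon, the chelated Z geometry of the enolate, the aprotic solvent and the slow release of 9 should secure both.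

Step 5
Reactants: 10 7-(3,4-dimethoxyphenyl)-[1,3]dioxolo[4,5-g]chromen-8-one
Product: 11 3-(3,4-dimethoxyphenyl)-6,7-dihydroxychromen-4-one
Conditions: BCl3 (1 M in CH2Cl2, 3 equiv), CH2Cl2, −78 → 0 °C; then H2O, rt
Reagents that add atoms: none
Why: Lewis-acid cleavage of the methylene acetal; BCl3 opens the O–CH2–O unit through an oxocarbenium ion far more easily than it cleaves an aryl methyl ether, and no methoxy group sits next to the carbonyl where chelation would assist demethylation. Aqueous work-up releases the catechol.

Step 6
Reactants: 11 3-(3,4-dimethoxyphenyl)-6,7-dihydroxychromen-4-one; 12 2-methylbut-3-yn-2-ol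
Product: 14 3-(3,4-dimethoxyphenyl)-6-hydroxy-7-(2-methylbut-3-yn-2-yloxy)chromen-4-one, via 2-methylbut-3-yn-2-yl trifluoroacetate 13 (not isolated)
Conditions: 12, TFAA, DBU, MeCN, −5 °C (forms 13); added to 11, DBU (1.05 equiv), CuCl2·2H2O (1 mol%), MeCN, −5 → 0 °C
Reagents that add atoms: none
Why: Copper-catalysed propargylic etherification of a phenol with a tertiary propargyl ester, which proceeds through a copper-bound propargyl cation equivalent. With one equivalent of base the phenoxide forms at 7-OH, the hydroxyl para to the C4 carbonyl and therefore the more acidic, so the ether is expected on O7.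

Step 7
Reactants: 14 3-(3,4-dimethoxyphenyl)-6-hydroxy-7-(2-methylbut-3-yn-2-yloxy)chromen-4-one
Product: 15 3-(3,4-dimethoxyphenyl)-6-methoxy-7-(2-methylbut-3-yn-2-yloxy)chromen-4-one
Conditions: MeI, K2CO3, acetone, rt
Reagents that add atoms: iodomethane, CI
Why: Williamson methylation of the one remaining phenol; the terminal alkyne and the tertiary ether are inert to K2CO3 and MeI at room temperature.

Step 8
Reactants: 15 3-(3,4-dimethoxyphenyl)-6-methoxy-7-(2-methylbut-3-yn-2-yloxy)chromen-4-one
Product: 16 3-(3,4-dimethoxyphenyl)-6-methoxy-7-(2-methylbut-3-en-2-yloxy)chromen-4-one
Conditions: H2 (1 atm), Pd/CaCO3 poisoned with Pb(OAc)2 (Lindlar catalyst), quinoline, EtOAc, rt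
Reagents that add atoms: none
Why: Lindlar semihydrogenation of the terminal alkyne to the vinyl group; the poisoned catalyst should leave the C2=C3 bond of ring C and the aryl ethers untouched if hydrogen uptake is stopped at one equivalent.

Step 9
Reactants: 16 3-(3,4-dimethoxyphenyl)-6-methoxy-7-(2-methylbut-3-en-2-yloxy)chromen-4-one
Product: 17 3-(3,4-dimethoxyphenyl)-7-hydroxy-6-methoxy-8-(3-methylbut-2-enyl)chromen-4-one (target)
Conditions: PhNEt2, 180 °C, argon
Reagents that add atoms: none
Why: Aromatic Claisen rearrangement ([3,3]-sigmatropic shift) through a chair transition state turns the 1,1-dimethylallyl ether into a 3-methylbut-2-enyl group on the ortho carbon. C6 carries methoxy, so a shift to that side gives a dienone that can only revert, and C8 is the only position where enolisation to the phenol completes the reaction; the basic solvent keeps the product from cyclising to a chroman.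

## Compound list

1 | sesamol (1,3-benzodioxol-5-ol) | Oc1ccc2OCOc2c1 | starting material
2 | 6-bromo-1,3-benzodioxol-5-ol | Oc1cc2OCOc2cc1Br | intermediate
3 | [(6-bromo-1,3-benzodioxol-5-yl)oxy]trimethylsilane | C[Si](C)(C)Oc1cc2OCOc2cc1Br | intermediate (not isolated)
4 | lithium 6-(trimethylsilyl)-1,3-benzodioxol-5-olate | [Li+].[O-]c1cc2OCOc2cc1[Si](C)(C)C | intermediate (not isolated)
5 | 6-(trimethylsilyl)-1,3-benzodioxol-5-yl trifluoromethanesulfonate | C[Si](C)(C)c1cc2OCOc2cc1OS(=O)(=O)C(F)(F)F | intermediate
6 | methyl (3,4-dimethoxyphenyl)acetate | COC(=O)Cc1ccc(OC)c(OC)c1 | starting material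
7 | methyl formate | COC=O | starting material
8 | methyl (Z)-2-(3,4-dimethoxyphenyl)-3-hydroxyacrylate | COC(=O)/C(=C\O)c1ccc(OC)c(OC)c1 | intermediate
9 | 4,5-methylenedioxybenzyne (5,6-didehydro-1,3-benzodioxole) | C1OC2=CC#CC=C2O1 | intermediate (not isolated)
10 | 7-(3,4-dimethoxyphenyl)-[1,3]dioxolo[4,5-g]chromen-8-one | COc1ccc(-c2coc3cc4OCOc4cc3c2=O)cc1OC | intermediate
11 | 3-(3,4-dimethoxyphenyl)-6,7-dihydroxychromen-4-one | COc1ccc(-c2coc3cc(O)c(O)cc3c2=O)cc1OC | intermediate
12 | 2-methylbut-3-yn-2-ol | CC(C)(O)C#C | starting material
13 | 2-methylbut-3-yn-2-yl trifluoroacetate | CC(C)(C#C)OC(=O)C(F)(F)F | intermediate (not isolated)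
14 | 3-(3,4-dimethoxyphenyl)-6-hydroxy-7-(2-methylbut-3-yn-2-yloxy)chromen-4-one | COc1ccc(-c2coc3cc(OC(C)(C)C#C)c(O)cc3c2=O)cc1OC | intermediate
15 | 3-(3,4-dimethoxyphenyl)-6-methoxy-7-(2-methylbut-3-yn-2-yloxy)chromen-4-one | COc1ccc(-c2coc3cc(OC(C)(C)C#C)c(OC)cc3c2=O)cc1OC | intermediate
16 | 3-(3,4-dimethoxyphenyl)-6-methoxy-7-(2-methylbut-3-en-2-yloxy)chromen-4-one | COc1ccc(-c2coc3cc(OC(C)(C)C=C)c(OC)cc3c2=O)cc1OC | intermediate
17 | 3-(3,4-dimethoxyphenyl)-7-hydroxy-6-methoxy-8-(3-methylbut-2-enyl)chromen-4-one | COc1ccc(-c2coc3c(CC=C(C)C)c(O)c(OC)cc3c2=O)cc1OC | target

## Step count and least certain steps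

Total step count: 9. Longest linear sequence: 8 steps (steps 1, 2, 4, 5, 6, 7, 8 and 9, from 1 to 17); step 3 is the one-step side branch that supplies 8.

Step 4 (key step).
- What may go wrong: arylation of the ambident enolate on carbon, after which the aryl anion adds to the formyl group and the adduct fragments, which amounts to insertion of the aryne into the C–CHO bond. Arynes are soft electrophiles, so this is the most likely failure. Further risks are protonation of the aryl anion before it reaches the ester, and deformylation of 8 by the methoxide that the step itself releases.
- Fallback by known chemistry, from 6 and 1, returning at 10: ester 6 is saponified with LiOH in aqueous THF to (3,4-dimethoxyphenyl)acetic acid F1. Sesamol 1 is acylated with F1 in BF3·OEt2 at 85 °C (Friedel–Crafts acylation ortho to the hydroxyl) to give 1-(6-hydroxy-1,3-benzodioxol-5-yl)-2-(3,4-dimethoxyphenyl)ethanone F2. F2 is heated with N,N-dimethylformamide dimethyl acetal in toluene, which supplies C2 and closes ring C, to give 10.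

Step 6.
- What may go wrong: loss of site selectivity with alkylation of both hydroxyls, oxidation of the free catechol by the divalent copper salt under basic conditions, and addition of the neighbouring 6-oxygen to the new alkyne.
- Fallback, from 11, returning at 15: the differentiation of the oxygens is separated from the propargylation. 11 is benzylated on the more acidic hydroxyl (BnBr, K2CO3 1.05 equiv, DMF, rt) to 7-(benzyloxy)-3-(3,4-dimethoxyphenyl)-6-hydroxychromen-4-one F3. F3 is methylated (MeI, K2CO3, acetone) to 7-(benzyloxy)-3-(3,4-dimethoxyphenyl)-6-methoxychromen-4-one F4. Hydrogenolysis (H2, Pd/C, EtOAc) gives 3-(3,4-dimethoxyphenyl)-7-hydroxy-6-methoxychromen-4-one F5. F5 has a single phenol and is propargylated with 13 under the copper conditions of step 6 to give 15.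

Step 9.
- What may go wrong: ionisation of the tertiary allyl ether with loss of isoprene and return of the phenol, and closure of the ortho-prenyl phenol to a chroman at the high temperature.
- Fallback, from 11, returning at 17: a primary allyl group is moved first and the two methyl groups are added afterwards. 11 is allylated on O7 (allyl bromide, K2CO3 1.05 equiv, DMF, rt) to 3-(3,4-dimethoxyphenyl)-6-hydroxy-7-(prop-2-enyloxy)chromen-4-one F6. F6 is methylated (MeI, K2CO3) to 3-(3,4-dimethoxyphenyl)-6-methoxy-7-(prop-2-enyloxy)chromen-4-one F7. Claisen rearrangement of F7 (PhNEt2, 200 °C), which a primary allyl ether tolerates well, gives 3-(3,4-dimethoxyphenyl)-7-hydroxy-6-methoxy-8-(prop-2-enyl)chromen-4-one F8. Cross-metathesis of F8 with 2-methylbut-2-ene and the second-generation Grubbs catalyst in CH2Cl2 at 40 °C gives 17.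

Step 5.
- What may go wrong: partial demethylation of the ring B methoxy groups if the acetal on the electron-poor ring A opens slowly and the mixture has to be warmed, or incomplete opening at low temperature.
- Fallback, from 10, returning at 11: the acetal carbon is oxidised and not ionised. 10 is treated with Pb(OAc)4 (tetravalent lead) in benzene at 60 °C to give racemic 7-(3,4-dimethoxyphenyl)-8-oxo-8H-[1,3]dioxolo[4,5-g]chromen-2-yl acetate F9. F9 is an acyloxy orthoformate and is hydrolysed by aqueous acetic acid in THF at room temperature to 11, conditions under which methyl ethers are inert.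

## Further compounds

F1 | step 4 | (3,4-dimethoxyphenyl)acetic acid | OC(=O)Cc1ccc(OC)c(OC)c1
F2 | step 4 | 1-(6-hydroxy-1,3-benzodioxol-5-yl)-2-(3,4-dimethoxyphenyl)ethanone | COc1ccc(CC(=O)c2cc3OCOc3cc2O)cc1OC
F3 | step 6 | 7-(benzyloxy)-3-(3,4-dimethoxyphenyl)-6-hydroxychromen-4-one | COc1ccc(-c2coc3cc(OCc4ccccc4)c(O)cc3c2=O)cc1OC
F4 | step 6 | 7-(benzyloxy)-3-(3,4-dimethoxyphenyl)-6-methoxychromen-4-one | COc1ccc(-c2coc3cc(OCc4ccccc4)c(OC)cc3c2=O)cc1OC
F5 | step 6 | 3-(3,4-dimethoxyphenyl)-7-hydroxy-6-methoxychromen-4-one | COc1ccc(-c2coc3cc(O)c(OC)cc3c2=O)cc1OC
F6 | step 9 | 3-(3,4-dimethoxyphenyl)-6-hydroxy-7-(prop-2-enyloxy)chromen-4-one | COc1ccc(-c2coc3cc(OCC=C)c(O)cc3c2=O)cc1OC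
F7 | step 9 | 3-(3,4-dimethoxyphenyl)-6-methoxy-7-(prop-2-enyloxy)chromen-4-one | COc1ccc(-c2coc3cc(OCC=C)c(OC)cc3c2=O)cc1OC
F8 | step 9 | 3-(3,4-dimethoxyphenyl)-7-hydroxy-6-methoxy-8-(prop-2-enyl)chromen-4-one | COc1ccc(-c2coc3c(CC=C)c(O)c(OC)cc3c2=O)cc1OC
F9 | step 5 | 7-(3,4-dimethoxyphenyl)-8-oxo-8H-[1,3]dioxolo[4,5-g]chromen-2-yl acetate (racemic) | COc1ccc(-c2coc3cc4OC(OC(C)=O)Oc4cc3c2=O)cc1OC
A1 | alternative 1 | methyl 2-acetoxy-4-hydroxy-5-methoxy-3-(3-methylbut-2-enyl)benzoate | COC(=O)c1cc(OC)c(O)c(CC=C(C)C)c1OC(C)=O
A2 | alternative 1 | methyl 4-acetoxy-3-(3-methylbut-2-enyl)-2-oxo-2H-pyran-5-carboxylate | COC(=O)C1=COC(=O)C(CC=C(C)C)=C1OC(C)=O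
A3 | alternative 1 | 2-methoxy-1,1-bis(trimethylsilyloxy)ethene | COC=C(O[Si](C)(C)C)O[Si](C)(C)C
A4 | alternative 2 | 4-methoxy-2-(3-methylbut-2-enyl)-3-(propan-2-yloxy)phenol | COc1ccc(O)c(CC=C(C)C)c1OC(C)C
A5 | alternative 2 | 4-ethenyl-4-methoxy-2-(3-methylbut-2-enyl)-3-(propan-2-yloxy)cyclobut-2-en-1-one | COC1(C=C)C(OC(C)C)=C(CC=C(C)C)C1=O
A6 | alternative 3 | 3-(3,4-dimethoxyphenyl)-6-methoxy-7-(methoxymethoxy)-8-(3-methylbut-2-enyl)chromen-4-one | COc1ccc(-c2coc3c(CC=C(C)C)c(OCOC)c(OC)cc3c2=O)cc1OC
A7 | alternative 3 | 1-[2-bromo-5-methoxy-4-(methoxymethoxy)-3-(3-methylbut-2-enyl)phenyl]-2-(3,4-dimethoxyphenyl)-3-hydroxyprop-2-en-1-one | COCOc1c(OC)cc(C(=O)C(=CO)c2ccc(OC)c(OC)c2)c(Br)c1CC=C(C)C
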